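The route rests on closing the seven-membered ring at C1–C10 (daucane numbering: C1 is the methyl-bearing fusion carbon, C10 its olefinic neighbour) by a divinylcyclopropane Cope rearrangement triggered by rhodium-carbenoid cyclopropanation, a formal (4+3) cycloaddition. The key step exploits the latent cyclohepta-1,4-diene of that ring: the C6 oxygen becomes a C5=C6 silyl enol ether, the C8 methyl a C8=C9 enoate, with C7H2 between. In one operation it forms the ring, the quaternary C1 and both handles from a 2-siloxydiene (made from (S)-terpinen-4-ol) and methyl 2-diazobut-3-enoate. Later, epoxidation and selenoxide elimination move C8=C9 to the 8-hydroxy-9-ene.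

Key step: step 7

Remark: enantiopure (S)-(+)-terpinen-4-ol is assumed as the chiral starting material; atoms carry daucane numbers (C4 bears OH and isopropyl, C5 is the fusion CH, C6 the ester carbon, C8 bears the C14 methyl) and β denotes the face of the C1 methyl group.

Step 1
Reactants: 1 (S)-(+)-terpinen-4-ol
Product: 2 (3S)-3-hydroxy-6-oxo-3-(propan-2-yl)heptanal
Conditions: O3, CH2Cl2/MeOH, −78 °C; then Me2S, −78 °C to rt
Reagents that add atoms: ozone, [O-][O+]=O
Why: Criegee ozonolysis cleaves the only C=C bond and reductive work-up gives the keto aldehyde, the carbinol stereocentre (the future C4) being untouched.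

Step 2
Reactants: 2 (3S)-3-hydroxy-6-oxo-3-(propan-2-yl)heptanal
Product: 3 (5R)-5-hydroxy-2-methyl-5-(propan-2-yl)cyclopent-1-ene-1-carbaldehyde
Conditions: piperidine (cat.), AcOH (cat.), toluene, 4 Å sieves, 60 °C
Reagents that add atoms: none
Why: Amine-catalysed intramolecular aldol condensation, in which the aldehyde enamine adds to the methyl ketone (5-exo-trig) and the new ring hydroxyl is lost to give the tetrasubstituted conjugated enal (the less strained of the two possible dehydration products), while C4 keeps its configuration.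

Step 3
Reactants: 3 (5R)-5-hydroxy-2-methyl-5-(propan-2-yl)cyclopent-1-ene-1-carbaldehyde
Product: 4 1-[(5R)-5-hydroxy-2-methyl-5-(propan-2-yl)cyclopent-1-en-1-yl]ethan-1-ol (both carbinol epimers)
Conditions: MeMgBr (2.5 equiv), THF, −78 to 0 °C; aq. NH4Cl
Reagents that add atoms: methylmagnesium bromide, C[Mg]Br
Why: Grignard 1,2-addition to the aldehyde (the first equivalent only deprotonates the tertiary hydroxyl); the new carbinol centre is of no consequence because it is oxidised next.

Step 4
Reactants: 4 1-[(5R)-5-hydroxy-2-methyl-5-(propan-2-yl)cyclopent-1-en-1-yl]ethan-1-ol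
Product: 5 1-[(5R)-5-hydroxy-2-methyl-5-(propan-2-yl)cyclopent-1-en-1-yl]ethan-1-one
Conditions: MnO2 (activated, excess), CH2Cl2, rt
Reagents that add atoms: none
Why: Manganese dioxide oxidises only the allylic secondary alcohol and leaves the tertiary one.

Step 5
Reactants: 5 1-[(5R)-5-hydroxy-2-methyl-5-(propan-2-yl)cyclopent-1-en-1-yl]ethan-1-one
Product: 6 triethyl({1-[(5R)-2-methyl-5-(propan-2-yl)-5-(triethylsilyloxy)cyclopent-1-en-1-yl]ethenyl}oxy)silane (2-siloxydiene)
Conditions: TESOTf (2.4 equiv), Et3N, CH2Cl2, −78 to 0 °C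
Reagents that add atoms: triethylsilyl trifluoromethanesulfonate, CC[Si](CC)(CC)OS(=O)(=O)C(F)(F)F
Why: Soft enolisation by silyl triflate and amine gives the kinetic 2-siloxydiene on the methyl side and silylates the tertiary hydroxyl in the same operation.

Step 6
Reactants: 7 methyl but-3-enoate
Product: 8 methyl 2-diazobut-3-enoate
Conditions: 4-acetamidobenzenesulfonyl azide, DBU, MeCN, 0 °C; used at once as a cold hexanes solution
Reagents that add atoms: 4-acetamidobenzenesulfonyl azide, CC(=O)Nc1ccc(cc1)S(=O)(=O)N=[N+]=[N-]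
Why: Regitz diazo transfer to the doubly activated α-methylene of the β,γ-unsaturated ester gives the vinyldiazoacetate, which is used cold and at once because it cyclises to a pyrazole on standing.

Step 7
Reactants: 6 2-siloxydiene; 8 methyl 2-diazobut-3-enoate
Product: 10 methyl 4β,6-bis(triethylsilyloxy)dauca-5,8-dien-14-oate, via cis-divinylcyclopropane 9 (not isolated)
Conditions: Rh2(S-DOSP)4 (dirhodium tetrakis[(S)-N-(4-dodecylphenylsulfonyl)prolinate], 1 mol %), hexanes, −40 °C, 8 added over 2 h; then 60 °C
Reagents that add atoms: none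
Why: The dirhodium carboxylate converts 8 into a donor/acceptor vinylcarbenoid that adds to the electron-rich terminal siloxy-substituted C6=C7 bond of 6 in a concerted [2+1] closure of the three-membered ring, the carbenoid vinyl group ending cis to the cyclopentenyl group and trans to the ester, which gives cis-divinylcyclopropane 9. Compound 9 then undergoes the divinylcyclopropane–cycloheptadiene Cope rearrangement, a [3,3]-sigmatropic shift through the compulsory boat transition state in which the C6–C8 bond breaks and the C1–C10 bond forms between the unsubstituted vinyl terminus and the methyl-bearing cyclopentene carbon, so that the seven-membered ring is closed by ring expansion and the C5=C6 silyl enol ether and the C8=C9 enoate are left behind. The closest known reaction type is the rhodium-carbenoid tandem cyclopropanation/Cope rearrangement (formal (4+3) cycloaddition) of vinyldiazoacetates with 1-vinylcycloalkenes, which is known to create methyl-bearing quaternary ring-fusion carbons under catalyst control. The only new stereocentre of 10, C1, is controlled by the chiral catalyst, which fixes the configuration of the cyclopropane carbons C6 and C8 as drawn in 9, and the boat geometry transfers it to C1 so that C10 bonds to the cyclopentene face anti to the C4 silyloxy group (C1 methyl cis to the C4 oxygen). The step needs site selectivity for the enol ether over the tetrasubstituted ring alkene, cis diastereoselectivity and catalyst control over the resident C4 centre; the electron-rich 1,1-disubstituted enol ether, the donor/acceptor nature of the carbenoid and the availability of both catalyst antipodes secure them, the S antipode being chosen by analogy with the known sense of induction of this catalyst, and warming completes the rearrangement at the tetrasubstituted terminus.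

Step 8
Reactants: 10 methyl 4β,6-bis(triethylsilyloxy)dauca-5,8-dien-14-oate
Product: 11 4β,6-bis(triethylsilyloxy)dauca-5,8-dien-14-ol
Conditions: i-Bu2AlH (2.2 equiv), CH2Cl2, −78 °C; Rochelle salt work-up
Reagents that add atoms: none
Why: Hydride 1,2-reduction of the conjugated ester gives the primary allylic alcohol; the silyl ether and the silyl enol ether are inert to i-Bu2AlH at low temperature.

Step 9
Reactants: 11 4β,6-bis(triethylsilyloxy)dauca-5,8-dien-14-ol
Product: 13 4β,6-bis(triethylsilyloxy)dauca-5,8-diene, via allylic mesylate 12 (not isolated)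
Conditions: MsCl, Et3N, THF, −40 °C; then LiEt3BH, −40 to 0 °C
Reagents that add atoms: none
Why: Mesylation followed by SN2 displacement with LiEt3BH deoxygenates the primary allylic position without moving the C8=C9 bond, which turns the former ester carbon into the C14 methyl group.

Step 10
Reactants: 13 4β,6-bis(triethylsilyloxy)dauca-5,8-diene
Product: 14 4β-hydroxy-5αH-dauc-8-en-6-one (trans-fused ketol)
Conditions: Bu4NF, AcOH (1:1), THF, 0 °C to rt
Reagents that add atoms: none
Why: Fluoride cleaves the silyl enol ether first and the enolate is protonated at C5 from the α face, anti to the C1 methyl and the still silylated C4 oxygen, which gives the trans-fused ketone (also the expected thermodynamic epimer, with the acyl branch trans to the vicinal isopropyl group); the tertiary silyl ether is then cleaved, and the acetic acid buffer suppresses retro-aldol cleavage, dehydration and conjugation of the β,γ-alkene.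

Step 11
Reactants: 14 4β-hydroxy-5αH-dauc-8-en-6-one
Product: 15 5αH-dauc-8-ene-4β,6α-diol (jaeschkeanadiol)
Conditions: Me4NBH(OAc)3, MeCN/AcOH (1:1), −20 °C
Reagents that add atoms: none
Why: Evans–Saksena reduction, in which the 4β-hydroxyl exchanges onto boron and delivers hydride intramolecularly to the β face of the C6 carbonyl, sets the 6α-hydroxyl (anti 1,3-diol).

Step 12
Reactants: 15 5αH-dauc-8-ene-4β,6α-diol
Product: 16 8α,9α-epoxy-5αH-daucane-4β,6α-diol
Conditions: VO(acac)2 (5 mol %), t-BuOOH, CH2Cl2, 0 °C to rt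
Reagents that add atoms: tert-butyl hydroperoxide, CC(C)(C)OO
Why: Hydroxyl-directed vanadium-catalysed epoxidation, in which the homoallylic 6α-hydroxyl binds the vanadium peroxide and delivers oxygen to the α face of C8=C9, sets the C8–O configuration.

Step 13
Reactants: 16 8α,9α-epoxy-5αH-daucane-4β,6α-diol
Product: 19 5αH-dauc-9-ene-4β,6α,8α-triol, via hydroxy selenide 17 (not isolated), via selenoxide 18 (not isolated)
Conditions: PhSeSePh, NaBH4, EtOH, reflux; then 30% H2O2, THF, 0 °C to rt
Reagents that add atoms: none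
Why: Epoxide opening by phenylselenolate at the less hindered secondary C9 (SN2) followed by selenoxide syn-elimination, which can only take a C10 hydrogen because C8 is fully substituted, moves the double bond to C9=C10 and leaves the 8α tertiary alcohol.

Step 14
Reactants: 19 5αH-dauc-9-ene-4β,6α,8α-triol; 20 4-acetoxybenzoic acid
Product: 22 6α-(4-hydroxybenzoyloxy)-5αH-dauc-9-ene-4β,8α-diol (target), via aryl acetate 21 (not isolated)
Conditions: DCC, DMAP, CH2Cl2, rt; then pyrrolidine, rt
Reagents that add atoms: none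
Why: Steglich esterification acylates the only secondary hydroxyl (both tertiary alcohols are inert), and pyrrolidine then cleaves the phenolic acetate by aminolysis much faster than the hindered benzoate.

Compound list
1 | (S)-(+)-terpinen-4-ol, (1S)-4-methyl-1-(propan-2-yl)cyclohex-3-en-1-ol | CC(C)[C@@]1(O)CC=C(C)CC1 | starting material
2 | (3S)-3-hydroxy-6-oxo-3-(propan-2-yl)heptanal | CC(C)[C@@](O)(CC=O)CCC(C)=O | intermediate
3 | (5R)-5-hydroxy-2-methyl-5-(propan-2-yl)cyclopent-1-ene-1-carbaldehyde | CC(C)[C@]1(O)CCC(C)=C1C=O | intermediate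
4 | 1-[(5R)-5-hydroxy-2-methyl-5-(propan-2-yl)cyclopent-1-en-1-yl]ethan-1-ol, mixture of carbinol epimers | CC(C)[C@]1(O)CCC(C)=C1C(C)O | intermediate
5 | 1-[(5R)-5-hydroxy-2-methyl-5-(propan-2-yl)cyclopent-1-en-1-yl]ethan-1-one | CC(C)[C@]1(O)CCC(C)=C1C(C)=O | intermediate
6 | triethyl({1-[(5R)-2-methyl-5-(propan-2-yl)-5-(triethylsilyloxy)cyclopent-1-en-1-yl]ethenyl}oxy)silane | CC(C)[C@]1(O[Si](CC)(CC)CC)CCC(C)=C1C(=C)O[Si](CC)(CC)CC | intermediate
7 | methyl but-3-enoate | C=CCC(=O)OC | starting material
8 | methyl 2-diazobut-3-enoate | C=CC(=[N+]=[N-])C(=O)OC | intermediate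
9 | methyl (1S,2R)-1-ethenyl-2-[(5R)-2-methyl-5-(propan-2-yl)-5-(triethylsilyloxy)cyclopent-1-en-1-yl]-2-(triethylsilyloxy)cyclopropane-1-carboxylate (ethenyl cis to cyclopentenyl) | CC(C)[C@]1(O[Si](CC)(CC)CC)CCC(C)=C1[C@]2(O[Si](CC)(CC)CC)C[C@@]2(C=C)C(=O)OC | intermediate (not isolated)
10 | methyl 4β,6-bis(triethylsilyloxy)dauca-5,8-dien-14-oate (1β-methyl, 4α-isopropyl, C5=C6 silyl enol ether, C8=C9 enoate) | CC(C)[C@]1(O[Si](CC)(CC)CC)CC[C@]2(C)CC=C(C(=O)OC)CC(O[Si](CC)(CC)CC)=C21 | intermediate
11 | 4β,6-bis(triethylsilyloxy)dauca-5,8-dien-14-ol | CC(C)[C@]1(O[Si](CC)(CC)CC)CC[C@]2(C)CC=C(CO)CC(O[Si](CC)(CC)CC)=C21 | intermediate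
12 | 4β,6-bis(triethylsilyloxy)dauca-5,8-dien-14-yl methanesulfonate | CC(C)[C@]1(O[Si](CC)(CC)CC)CC[C@]2(C)CC=C(COS(C)(=O)=O)CC(O[Si](CC)(CC)CC)=C21 | intermediate (not isolated)
13 | 4β,6-bis(triethylsilyloxy)dauca-5,8-diene | CC(C)[C@]1(O[Si](CC)(CC)CC)CC[C@]2(C)CC=C(C)CC(O[Si](CC)(CC)CC)=C21 | intermediate
14 | 4β-hydroxy-5αH-dauc-8-en-6-one | CC(C)[C@]1(O)CC[C@]2(C)CC=C(C)CC(=O)[C@H]21 | intermediate
15 | 5αH-dauc-8-ene-4β,6α-diol (jaeschkeanadiol) | CC(C)[C@]1(O)CC[C@]2(C)CC=C(C)C[C@H](O)[C@H]21 | intermediate
16 | 8α,9α-epoxy-5αH-daucane-4β,6α-diol | CC(C)[C@]1(O)CC[C@]2(C)C[C@@H]3O[C@]3(C)C[C@H](O)[C@H]21 | intermediate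
17 | 9β-(phenylselanyl)-5αH-daucane-4β,6α,8α-triol | CC(C)[C@]1(O)CC[C@]2(C)C[C@@H]([Se]c3ccccc3)[C@](C)(O)C[C@H](O)[C@H]21 | intermediate (not isolated)
18 | 9β-(phenylseleninyl)-5αH-daucane-4β,6α,8α-triol (selenoxide) | CC(C)[C@]1(O)CC[C@]2(C)C[C@@H]([Se](=O)c3ccccc3)[C@](C)(O)C[C@H](O)[C@H]21 | intermediate (not isolated)
19 | 5αH-dauc-9-ene-4β,6α,8α-triol | CC(C)[C@]1(O)CC[C@]2(C)C=C[C@](C)(O)C[C@H](O)[C@H]21 | intermediate
20 | 4-acetoxybenzoic acid | CC(=O)Oc1ccc(cc1)C(O)=O | starting material
21 | 6α-(4-acetoxybenzoyloxy)-5αH-dauc-9-ene-4β,8α-diol | CC(C)[C@]1(O)CC[C@]2(C)C=C[C@](C)(O)C[C@H](OC(=O)c3ccc(OC(C)=O)cc3)[C@H]21 | intermediate (not isolated)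
22 | 6α-(4-hydroxybenzoyloxy)-5αH-dauc-9-ene-4β,8α-diol | CC(C)[C@]1(O)CC[C@]2(C)C=C[C@](C)(O)C[C@H](OC(=O)c3ccc(O)cc3)[C@H]21 | target

Total step count: 14. Longest linear sequence: 13 steps (1 to 22 through steps 1–5 and 7–14; step 6 is a one-step branch).

Steps most likely to fail

Step 7 (key step). The resident C4 centre may oppose the catalyst, giving poor facial selectivity at the enol ether and hence a mixture of C1 epimers. The donor–acceptor cyclopropane may also open to a zwitterion, eroding stereochemical transfer or diverting to formal (3+2) adducts. Finally, the hindered diene may react more slowly than the carbenoid dimerises or the diazo ester cyclises. The R antipode of the catalyst would be tried first. The fallback is the thermal rearrangement of a 2-siloxy-cis-divinylcyclopropane built stepwise; it sets out from 3 and comes back at 13. Enal 3 is coupled with 2-methyl-2-vinyloxirane by iridium-catalysed tert-(hydroxy)prenylation ([Ir(cod)Cl]2, the Tol-BINAP antipode that gives the quaternary centre shown, 4-chloro-3-nitrobenzoic acid, K3PO4, 2-propanol as reductant, THF, 60 °C) to give triol F1, whose quaternary carbon carries methyl, vinyl and CH2OH. MnO2 oxidises the allylic carbinol to hydroxy ketone F2, and I2/PPh3/imidazole converts the primary alcohol to iodide F3. SmI2 (THF, −78 °C) closes cyclopropanol F4 by a 3-exo Barbier reaction; the isomer with vinyl cis to cyclopentenyl is separated from the trans isomer. TESOTf/2,6-lutidine gives bis-silyl ether F5, which on heating in toluene (110 °C) undergoes the stereospecific boat Cope rearrangement to 13.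

Step 2. In the aldol intermediate both tertiary hydroxyls are β to the aldehyde, so the C4 hydroxyl may be lost in place of the ring hydroxyl; retro-aldol cleavage of the β-hydroxy aldehyde may also compete. The fallback carries the C4 oxygen as a silyl ether through a stepwise aldol and dehydration; it sets out from 1 and comes back at 3. TESOTf/2,6-lutidine converts 1 to silyl ether F6, and ozonolysis (O3, then Me2S) gives keto aldehyde F7. Pyrrolidine/AcOH at rt gives aldol F8, in which the only free hydroxyl is the new ring hydroxyl. The Burgess reagent dehydrates that hydroxyl selectively to silylated enal F9, and Bu4NF/AcOH returns 3.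

Step 11. The tertiary 4β-hydroxyl may exchange onto boron too slowly for internal delivery, so that external hydride attack from the open α face gives the 6β-alcohol. The fallback uses that bias on purpose and then inverts; it sets out from 14 and comes back at 15. LiBH(s-Bu)3 (THF, −78 °C) reduces 14 from the α face to 6β-alcohol F10. Mitsunobu inversion with 4-nitrobenzoic acid (PPh3, DIAD, toluene) gives 6α-(4-nitrobenzoate) F11, and K2CO3/MeOH returns 15.

Further compounds
F1 | step 7 | (2S)-2-ethenyl-1-[(5R)-5-hydroxy-2-methyl-5-(propan-2-yl)cyclopent-1-en-1-yl]-2-methylpropane-1,3-diol (carbinol epimer set by the catalyst, oxidised next) | CC(C)[C@]1(O)CCC(C)=C1C(O)[C@@](C)(C=C)CO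
F2 | step 7 | (2S)-2-(hydroxymethyl)-1-[(5R)-5-hydroxy-2-methyl-5-(propan-2-yl)cyclopent-1-en-1-yl]-2-methylbut-3-en-1-one | CC(C)[C@]1(O)CCC(C)=C1C(=O)[C@@](C)(C=C)CO
F3 | step 7 | (2R)-1-[(5R)-5-hydroxy-2-methyl-5-(propan-2-yl)cyclopent-1-en-1-yl]-2-(iodomethyl)-2-methylbut-3-en-1-one | CC(C)[C@]1(O)CCC(C)=C1C(=O)[C@@](C)(C=C)CI
F4 | step 7 | (1S,2R)-2-ethenyl-1-[(5R)-5-hydroxy-2-methyl-5-(propan-2-yl)cyclopent-1-en-1-yl]-2-methylcyclopropan-1-ol (ethenyl cis to cyclopentenyl) | CC(C)[C@]1(O)CCC(C)=C1[C@]2(O)C[C@@]2(C=C)C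
F5 | step 7 | bis(triethylsilyl) ether of F4 | CC(C)[C@]1(O[Si](CC)(CC)CC)CCC(C)=C1[C@]2(O[Si](CC)(CC)CC)C[C@@]2(C=C)C
F6 | step 2 | triethylsilyl ether of (S)-terpinen-4-ol | CC(C)[C@@]1(O[Si](CC)(CC)CC)CC=C(C)CC1
F7 | step 2 | (3S)-6-oxo-3-(propan-2-yl)-3-(triethylsilyloxy)heptanal | CC(C)[C@@](O[Si](CC)(CC)CC)(CC=O)CCC(C)=O
F8 | step 2 | (5R)-2-hydroxy-2-methyl-5-(propan-2-yl)-5-(triethylsilyloxy)cyclopentane-1-carbaldehyde (mixture at the two new centres) | CC(C)[C@]1(O[Si](CC)(CC)CC)CCC(C)(O)C1C=O
F9 | step 2 | (5R)-2-methyl-5-(propan-2-yl)-5-(triethylsilyloxy)cyclopent-1-ene-1-carbaldehyde | CC(C)[C@]1(O[Si](CC)(CC)CC)CCC(C)=C1C=O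
F10 | step 11 | 5αH-dauc-8-ene-4β,6β-diol | CC(C)[C@]1(O)CC[C@]2(C)CC=C(C)C[C@@H](O)[C@H]21
F11 | step 11 | 6α-(4-nitrobenzoyloxy)-5αH-dauc-8-en-4β-ol | CC(C)[C@]1(O)CC[C@]2(C)CC=C(C)C[C@H](OC(=O)c3ccc(cc3)[N+]([O-])=O)[C@H]21
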